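The easy step is to set G against D in the flasks below, all of them stirred at constant volume.

| flask | D | G | remark | time |
|---|---|---|---|---|
| noon | 17 mM | 15.3 mM | run made earlier |  |
| spring | 17 mM | 7.7 mM | run made earlier |  |
| autumn | 17 mM | 31 mM | run made earlier |  |
| dawn | 8.5 mM | 15.3 mM | run made earlier |  |
| amber | 17 mM | 15.3 mM | everything together at the start | 3.0 h |
| blue | 17 mM | 15.3 mM (in portions, 4, over 2.5 h) | first portion at the start, last at 2.5 h | 3.0 h |
| teal | 17 mM | 15.3 mM (fed, over 2.5 h) | all else is in the flask from the start; the feed brings no volume worth counting | 3.0 h |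
| grey | 17 mM (fed, over 2.5 h) | 15.3 mM | all else is in the flask from the start; the feed brings no volume worth counting | 3.0 h |

- noon (time / h: E / %, D / %): 0.417: 43, 50; 0.833: 42, 40; 1.33: 43, 39; 1.50: 38, 32; 2.00: 38, 26; 2.50: 39, 25; 3.00: 37, 20
- spring (time / h: E / %, D / %): 0.250: 20, 73; 0.417: 22, 70; 0.667: 23, 66; 1.00: 23, 63; 1.50: 21, 54; 2.50: 17, 44; 4.00: 15, 35
- autumn (time / h: E / %, D / %): 0.200: 70, 25; 0.500: 87, 12; 1.00: 84, 6; 1.50: 86, 8; 2.00: 85, 0; 3.00: 85, 3; 4.00: 87, 2
- dawn (time / h: E / %, D / %): 0.250: 65, 33; 0.500: 75, 25; 1.00: 82, 11; 2.00: 85, 2; 4.00: 88, 1

(scatter of a reading: 2 percentage points)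

- the analysis behind the earlier runs scatters by 2 percentage points, standard deviation

* which flask leads in amount of E, in percent of the D charged ("all alike" within 1.5 percentage points) (amber / blue / teal / grey / all alike)
* how much E is there at the end, in percent of the D charged: amber
* how much E is there at the end, in percent of the D charged: blue
* how much E is there at the end, in percent of the D charged: teal
* how much E is there at the end, in percent of the D charged: grey

Amber, blue, teal and grey each get 15.3 mM of G and 17 mM of D, so G comes to 90.0 % of the D charge. If each E took one G, that would be your first bound from above. The runs lower it. The readings of E level off at 23 % in the spring run, 43 % in the noon run and 87 % in the autumn run, which is about half of the G charged in each, so each E reads as costing two G. Read so, with the scatter of those readings, the bound tightens to 45.0 %, the ceiling: the G charge divided by two, as a fraction of the D charge.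

Now the bound from below, which is my own reckoning. The noon run has the amber recipe, and its E fell from 43 % to 37 % while D fell from 50 % to 20 %. On a straight line, that is an exposure of 0.904 h at the whole D charge. Take the loss of E as proportional to this exposure. With E at the ceiling, the charge minus E leaves 55.0 % for D. Held for the whole 3.0 h, that is an exposure of 1.65 h, larger than in the noon run, and on this reckoning it brings E down to 34.2 %. Your bracket runs from that floor, an estimate and not a proof, to the ceiling.

The forecast gives amber 37.5 %, blue 36.5 %, teal 35.5 % and grey 41 %, and so grey leads, on the ground that “Feeding D keeps D low while E forms”. Its values lie inside the bracket, which gives one range for the four flasks.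

The flasks give amber 37.9 %, blue 35.2 %, teal 36.5 % and grey 41.7 %, so grey leads, 3.3 percentage points below the ceiling, and blue stays above the floor.

    D + G → L + E (k = 0.160 M⁻¹ s⁻¹)
    G + L ⇌ Z, settled at all times (K = 29000 M⁻¹)
    D ⇌ Q (K = 3.20, k = 2.10 × 10⁻⁵ s⁻¹)
    D + E → J (k = 0.00580 M⁻¹ s⁻¹)
    D + L → X (k = 0.00550 M⁻¹ s⁻¹)

In the scheme each E takes one G and comes with one L, and L can bind a further G as Z. Take grey with D cut to 4.2 mM. The ceiling becomes 182 %, above the whole D charge, so the reckoning makes D the limiting reagent, and E at the whole charge leaves 45.1 % of the G. That flask ends with D at 0.908 %, E at 96.4 % and G at 46.8 %.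

The earlier runs and the new flask were computed with constants of no real substance; the scatter is artificial.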